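**Retrosynthetic overview**

1. Target 35 ⇐ lactone 34 (i-Bu2AlH) ⇐ ketone 33 (CH3 added to C6) ⇐ exo-methylene keto lactone 30 + hydroazulenylacetic acid 16; the CH2–CH2 link is made by a decarboxylative Giese addition.
2. The cyclohexane ring C4a–C5–C6–C7–C8–C8a of the oxadecalin (chromene numbering: O1, C2 lactol, C4a quaternary C–CH3, C8a O–CH) is closed last, from the monocyclic enol-lactone diazo ketone 25: carbenoid cyclopropanation of the enol double bond (future C4a–C8a), then strain-release cleavage of the C5–C8a cyclopropane bond with a silane.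
3. Enabling feature: C8a carries the pyran oxygen and C6 the carbinol oxygen, 1,4 to each other across C5. As ring-oxygen donor and C6-ketone acceptor they sit on the two ends of the cyclopropane bond that has to break, while C5–C4a is the bond that stays.
4. Pyranone ring: retro-Claisen opening of the acrylate adduct of 2-methylcyclopentane-1,3-dione, then enol lactonisation. Hydroazulene: asymmetric conjugate addition to 4,4-dimethylcyclohexenone, one-carbon enlargement to the cycloheptenone, SmI2 ketyl–enone closure of the cyclopentanol, Johnson–Claisen rearrangement for the side chain.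
5. Order of ring formation: cycloheptene (step 3), cyclopentane (step 7), pyranone (step 13), cyclohexane (step 16).

Key step: step 16

Assumption 1: the hemiacetal carbon C2 of 35 epimerises through the open hydroxy aldehyde, so the route delivers the lactol and the drawn anomer (2S, equatorial OH) is taken to be reached at equilibrium or on crystallisation.
Assumption 2: in the catalyst-controlled steps 1, 8 and 16 the catalyst enantiomer is written as predicted from the closest models; should a pilot run show the opposite sense, the mirror-image catalyst is used.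

**Route**

Step 1
Reactants: 1 4,4-dimethylcyclohex-2-en-1-one; 2 2-(2-bromoethyl)-2-methyl-1,3-dioxolane
Product: 6 (S)-{[4,4-dimethyl-3-[2-(2-methyl-1,3-dioxolan-2-yl)ethyl]cyclohex-1-en-1-yl]oxy}trimethylsilane, via Grignard reagent 3 (not isolated), via dialkylzinc 4 (not isolated), via zinc enolate 5 (not isolated)
Conditions: 2, Mg, THF; ZnCl2 (0.5 equiv), 1,4-dioxane, filter; Cu(OTf)2 (2 mol%), (R)-1,1'-binaphthyl-2,2'-diyl N,N-bis[(S)-1-phenylethyl]phosphoramidite (4 mol%), 1, toluene, −30 °C; TMSOTf, −30 to 0 °C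
Reagents that add atoms: trimethylsilyl trifluoromethanesulfonate, C[Si](C)(C)OS(=O)(=O)C(F)(F)F
Why: Copper-catalysed asymmetric conjugate addition of a dialkylzinc to the cyclohexenone, in which the phosphoramidite-bound copper alkyl selects one enone face and so sets the side-chain carbon (S), followed by O-silylation of the regiodefined zinc enolate.

Step 2
Reactants: 6 silyl enol ether
Product: 7 4,4-dimethyl-5-[2-(2-methyl-1,3-dioxolan-2-yl)ethyl]-1-(trimethylsilyloxy)bicyclo[4.1.0]heptane (side-chain carbon as in 6, cyclopropane diastereomers)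
Conditions: CH2I2, Zn–Cu couple, Et2O, reflux
Reagents that add atoms: diiodomethane, ICI
Why: Simmons–Smith cyclopropanation of the electron-rich silyl enol ether; both new stereocentres are destroyed in step 3, so the diastereomer ratio is of no consequence.

Step 3
Reactants: 7 siloxycyclopropane
Product: 9 (S)-5,5-dimethyl-4-[2-(2-methyl-1,3-dioxolan-2-yl)ethyl]cyclohept-2-en-1-one, via chloro ketone 8 (not isolated)
Conditions: FeCl3 (2.2 equiv), pyridine, DMF, 0 °C; then NaOAc, MeOH, reflux
Reagents that add atoms: none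
Why: Oxidative ring enlargement of a siloxycyclopropane (one-electron oxidation, β-scission of the internal cyclopropane bond, chlorine transfer to the β-keto radical) followed by dehydrochlorination should give the cyclohept-2-enone without touching the existing stereocentre.

Step 4
Reactants: 9 cycloheptenone
Product: 10 (4S)-5,5,7-trimethyl-4-[2-(2-methyl-1,3-dioxolan-2-yl)ethyl]cyclohept-2-en-1-one (C7 epimers)
Conditions: LiN(i-Pr)2, THF, −78 °C; MeI
Reagents that add atoms: iodomethane, CI
Why: Kinetic α'-deprotonation of the enone gives the cross-conjugated enolate, which is C-methylated (enolate alkylation); the new centre becomes sp2 in step 5.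

Step 5
Reactants: 10 α'-methyl enone
Product: 11 (S)-2,4,4-trimethyl-5-[2-(2-methyl-1,3-dioxolan-2-yl)ethyl]cyclohepta-2,6-dien-1-one
Conditions: 2-iodoxybenzoic acid (2.5 equiv), DMSO–fluorobenzene, 70 °C
Reagents that add atoms: none
Why: Dehydrogenation of the saturated α',β' side of the ketone by 2-iodoxybenzoic acid through its enol should give the cross-conjugated dienone, the only unsaturation pattern open to this ketone.

Step 6
Reactants: 11 dienone ketal
Product: 12 (S)-2,4,4-trimethyl-5-(3-oxobutyl)cyclohepta-2,6-dien-1-one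
Conditions: 1 M HCl, THF, 25 °C
Reagents that add atoms: water, O
Why: Acid-catalysed hydrolysis of the dioxolane frees the methyl ketone.

Step 7
Reactants: 12 dienone methyl ketone
Product: 13 (1S,3aS,8aS)-1-hydroxy-1,4,4,6-tetramethyl-2,3,3a,4,8,8a-hexahydroazulen-7(1H)-one (cis-fused, OH syn to both ring-fusion hydrogens)
Conditions: SmI2 (2.2 equiv), t-BuOH (2 equiv), THF, −78 °C
Reagents that add atoms: none
Why: Samarium diiodide ketyl–olefin (ketyl–enone) 5-exo cyclisation onto the β-carbon of the disubstituted enone; the short tether enforces the cis ring fusion and the samarium-bound oxygen turns away from the enone, which places OH on the face of the ring-fusion hydrogens.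

Step 8
Reactants: 13 hydroxy enone
Product: 14 (1S,3aS,7R,8aS)-1,4,4,6-tetramethyl-1,2,3,3a,4,7,8,8a-octahydroazulene-1,7-diol
Conditions: (S)-2-methyl-CBS-oxazaborolidine (0.5 equiv), BH3·SMe2 (2.5 equiv), THF, −20 °C; MeOH
Reagents that add atoms: none
Why: Corey–Bakshi–Shibata reduction, in which reagent control (the α-methylalkenyl arm as the large group) and hydride approach from the convex face of the cis-fused bicycle should both give the (7R)-carbinol.

Step 9
Reactants: 14 allylic alcohol
Product: 15 ethyl 2-[(1S,3aS,5R,8aS)-1-hydroxy-1,4,4,6-tetramethyl-1,2,3,3a,4,5,8,8a-octahydroazulen-5-yl]acetate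
Conditions: MeC(OEt)3, EtCO2H (cat.), xylene, 140 °C
Reagents that add atoms: triethyl orthoacetate, CC(OCC)(OCC)OCC
Why: Johnson–Claisen rearrangement, whose suprafacial [3,3] shift transfers the C7 carbinol configuration to the new C–C bond at C5 and moves the double bond to C6=C7.

Step 10
Reactants: 15 ethyl ester
Product: 16 2-[(1S,3aS,5R,8aS)-1-hydroxy-1,4,4,6-tetramethyl-1,2,3,3a,4,5,8,8a-octahydroazulen-5-yl]acetic acid
Conditions: LiOH, THF–MeOH–H2O, 25 °C; then 1 M HCl
Reagents that add atoms: lithium hydroxide, [Li+].[OH-]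
Why: Saponification of the unhindered ethyl ester leaves all stereocentres untouched.

Step 11
Reactants: 17 2-methylcyclopentane-1,3-dione; 18 tert-butyl acrylate
Product: 19 tert-butyl 3-(1-methyl-2,5-dioxocyclopentyl)propanoate
Conditions: Et3N, MeCN, 70 °C
Reagents that add atoms: none
Why: Michael addition of the acidic cyclic 1,3-diketone to the acrylate gives the achiral 2,2-disubstituted dione.

Step 12
Reactants: 19 dione ester
Product: 20 1-benzyl 8-tert-butyl 5-methyl-4-oxooctanedioate (racemic)
Conditions: BnOH (3 equiv), NaH (0.2 equiv), THF, 0 to 25 °C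
Reagents that add atoms: benzyl alcohol, OCc1ccccc1
Why: Retro-Claisen cleavage of the non-enolisable 1,3-diketone by benzyl alkoxide opens the five-membered ring and gives two differentiated ester arms, the hindered tert-butyl ester staying out of Claisen-type side reactions.

Step 13
Reactants: 20 keto diester
Product: 22 benzyl 3-(5-methyl-2-oxo-3,4-dihydro-2H-pyran-6-yl)propanoate, via keto acid 21 (not isolated)
Conditions: CF3CO2H, CH2Cl2, 25 °C; evaporate; Ac2O, NaOAc, 120 °C
Reagents that add atoms: none
Why: Acidolysis of the tert-butyl ester and enol lactonisation of the resulting δ-keto acid should give the more substituted, endocyclic enol lactone, which erases the stereocentre of 20.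

Step 14
Reactants: 22 benzyl ester
Product: 23 3-(5-methyl-2-oxo-3,4-dihydro-2H-pyran-6-yl)propanoic acid
Conditions: H2 (1 atm), Pd/C, EtOAc, 25 °C
Reagents that add atoms: none
Why: Hydrogenolysis of the benzyl ester, the tetrasubstituted enol-lactone double bond being too hindered for hydrogenation under these conditions.

Step 15
Reactants: 23 acid
Product: 25 6-(4-diazo-3-oxobutyl)-5-methyl-3,4-dihydro-2H-pyran-2-one, via acid chloride 24 (not isolated)
Conditions: (COCl)2, DMF (cat.), CH2Cl2, 0 °C; then CH2N2 (3 equiv), Et2O, 0 °C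
Reagents that add atoms: diazomethane, C=[N+]=[N-]
Why: Acylation of diazomethane by the acid chloride (the first stage of an Arndt–Eistert sequence) gives the terminal diazo ketone under conditions the enol lactone should survive.

Step 16
Reactants: 25 diazo ketone
Product: 27 (4aS,8aS)-4a-methyl-6-[(triethylsilyl)oxy]-3,4,4a,7,8,8a-hexahydro-2H-chromen-2-one, via cyclopropane 26 (not isolated)
Conditions: [Cu(MeCN)4]PF6 (5 mol%), 2,2'-(propane-2,2-diyl)bis[(4S)-4-tert-butyl-4,5-dihydro-1,3-oxazole] (6 mol%), CH2Cl2, 25 °C, slow addition of 25; then Et3SiH (2 equiv), Et3SiOTf (0.2 equiv), −78 to −30 °C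
Reagents that add atoms: triethylsilane, CC[SiH](CC)CC
Why: Proposed new method: the copper carbenoid from the terminal diazo ketone adds to the electron-rich tetrasubstituted enol-lactone double bond C5=C6 of the pyranone (closest known reaction type: copper–bis(oxazoline)-catalysed enantioselective intramolecular cyclopropanation of enol silyl ethers by diazo ketones) to give the oxycyclopropyl ketone 26, in which the lactone ring oxygen (donor) and the ketone (acceptor) sit on the two ends of one cyclopropane bond; Et3SiOTf then silylates the ketone, that bond breaks with release of ring strain (the known acid-induced fragmentation of oxycyclopropyl ketones to 1,4-dicarbonyl compounds), and the acyloxocarbenium ion is reduced by Et3SiH, which regenerates Et3SiOTf (ionic hydrogenation). The cyclohexane ring is closed as a net 6-endo alkylation of the enol β-carbon by the carbenoid carbon: a bicyclo[3.1.0]hexan-2-one forms first (five-membered ring plus cyclopropane), and cleavage of its internal bond enlarges it to the six-membered silyl enol ether. The quaternary carbon C4a is set by the chiral catalyst, which selects the enantioface of the flat, achiral enol lactone, and the ring-fusion carbon C8a is set when hydride adds to the oxocarbenium ion axially and anti to the angular methyl group, which gives the trans ring fusion. The step needs carbene transfer to the only C=C bond (five-ring formation is favoured over C–H insertion), cleavage of the donor–acceptor bond and not of the other two cyclopropane bonds (secured by the oxygen on C8a and the carbonyl next to the carbenoid carbon), and a regiodefined enol ether for step 17 (it can only form towards the former carbenoid carbon).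

Step 17
Reactants: 27 silyl enol ether
Product: 30 (4aS,8aS)-4a-methyl-5-methylideneoctahydro-2H-chromene-2,6-dione, via Mannich base 28 (not isolated), via methiodide 29 (not isolated)
Conditions: [Me2N=CH2]I, CH2Cl2, 25 °C; MeI; aq. NaHCO3, 25 °C
Reagents that add atoms: dimethyl(methylidene)ammonium iodide, C[N+](C)=C.[I-]
Why: Mannich reaction of the regiodefined silyl enol ether with the iminium salt at C5, then quaternisation and β-elimination (α-methylenation), the site being fixed by the enol ether from step 16.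

Step 18
Reactants: 16 hydroazulenylacetic acid; 30 exo-methylene keto lactone
Product: 33 (4aS,5S,8aS)-5-{2-[(1S,3aS,5R,8aS)-1-hydroxy-1,4,4,6-tetramethyl-1,2,3,3a,4,5,8,8a-octahydroazulen-5-yl]ethyl}-4a-methyloctahydro-2H-chromene-2,6-dione, via phthalimidyl ester 31 (not isolated), via C5 epimer 32 (not isolated)
Conditions: 16, N-hydroxyphthalimide, i-PrN=C=N-i-Pr, DMAP (cat.), CH2Cl2, 25 °C; then 30 (1.5 equiv), Ni(ClO4)2·6H2O (20 mol%), Zn, LiCl, MeCN, 25 °C; then DBU (0.2 equiv), CH2Cl2, 25 °C
Reagents that add atoms: none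
Why: Nickel-catalysed decarboxylative Giese addition of the primary radical from the redox-active ester to the terminal carbon of the α-methylene ketone joins the halves, and base equilibration of the epimerisable C5 (α to the ketone) should funnel both epimers into the one with the equatorial side chain.

Step 19
Reactants: 33 keto lactone
Product: 34 (4aS,5S,6R,8aS)-6-hydroxy-5-{2-[(1S,3aS,5R,8aS)-1-hydroxy-1,4,4,6-tetramethyl-1,2,3,3a,4,5,8,8a-octahydroazulen-5-yl]ethyl}-4a,6-dimethyloctahydro-2H-chromen-2-one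
Conditions: MeMgBr, CeCl3, THF, −78 °C; aq. NH4Cl
Reagents that add atoms: methylmagnesium bromide, C[Mg]Br
Why: Organocerium 1,2-addition, selective for the ketone over the lactone; axial attack is blocked by the syn-axial angular methyl group on C4a, so the methyl group should enter equatorially and leave the C6 hydroxyl axial.

Step 20
Reactants: 34 hydroxy lactone
Product: 35 (2S,4aS,5S,6R,8aS)-5-{2-[(1S,3aS,5R,8aS)-1-hydroxy-1,4,4,6-tetramethyl-1,2,3,3a,4,5,8,8a-octahydroazulen-5-yl]ethyl}-4a,6-dimethyloctahydro-2H-chromene-2,6-diol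
Conditions: i-Bu2AlH, CH2Cl2, −78 °C; aq. potassium sodium tartrate
Reagents that add atoms: none
Why: Partial reduction of the δ-lactone with i-Bu2AlH stops at the lactol, whose hemiacetal carbon equilibrates (assumption 1).

**Compound list**

1 | 4,4-dimethylcyclohex-2-en-1-one | CC1(C)CCC(=O)C=C1 | starting material
2 | 2-(2-bromoethyl)-2-methyl-1,3-dioxolane | CC1(CCBr)OCCO1 | starting material
3 | [2-(2-methyl-1,3-dioxolan-2-yl)ethyl]magnesium bromide | CC1(CC[Mg]Br)OCCO1 | intermediate
4 | bis[2-(2-methyl-1,3-dioxolan-2-yl)ethyl]zinc | CC1(CC[Zn]CCC2(C)OCCO2)OCCO1 | intermediate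
5 | alkylzinc enolate of (S)-4,4-dimethyl-3-[2-(2-methyl-1,3-dioxolan-2-yl)ethyl]cyclohexanone | CC1(CC[Zn]OC2=C[C@H](CCC3(C)OCCO3)C(C)(C)CC2)OCCO1 | intermediate
6 | (S)-{[4,4-dimethyl-3-[2-(2-methyl-1,3-dioxolan-2-yl)ethyl]cyclohex-1-en-1-yl]oxy}trimethylsilane | C[Si](C)(C)OC1=C[C@H](CCC2(C)OCCO2)C(C)(C)CC1 | intermediate
7 | 4,4-dimethyl-5-[2-(2-methyl-1,3-dioxolan-2-yl)ethyl]-1-(trimethylsilyloxy)bicyclo[4.1.0]heptane (cyclopropane diastereomers) | C[Si](C)(C)OC12CCC(C)(C)[C@@H](CCC3(C)OCCO3)C1C2 | intermediate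
8 | (4R)-3-chloro-5,5-dimethyl-4-[2-(2-methyl-1,3-dioxolan-2-yl)ethyl]cycloheptan-1-one (C3 epimers) | O=C1CC(Cl)[C@H](CCC2(C)OCCO2)C(C)(C)CC1 | intermediate
9 | (S)-5,5-dimethyl-4-[2-(2-methyl-1,3-dioxolan-2-yl)ethyl]cyclohept-2-en-1-one | O=C1C=C[C@H](CCC2(C)OCCO2)C(C)(C)CC1 | intermediate
10 | (4S)-5,5,7-trimethyl-4-[2-(2-methyl-1,3-dioxolan-2-yl)ethyl]cyclohept-2-en-1-one (C7 epimers) | CC1CC(C)(C)[C@@H](CCC2(C)OCCO2)C=CC1=O | intermediate
11 | (S)-2,4,4-trimethyl-5-[2-(2-methyl-1,3-dioxolan-2-yl)ethyl]cyclohepta-2,6-dien-1-one | CC1=CC(C)(C)[C@@H](CCC2(C)OCCO2)C=CC1=O | intermediate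
12 | (S)-2,4,4-trimethyl-5-(3-oxobutyl)cyclohepta-2,6-dien-1-one | CC1=CC(C)(C)[C@@H](CCC(C)=O)C=CC1=O | intermediate
13 | (1S,3aS,8aS)-1-hydroxy-1,4,4,6-tetramethyl-2,3,3a,4,8,8a-hexahydroazulen-7(1H)-one | CC=1C(=O)C[C@H]2[C@H](CC[C@]2(C)O)C(C)(C)C=1 | intermediate
14 | (1S,3aS,7R,8aS)-1,4,4,6-tetramethyl-1,2,3,3a,4,7,8,8a-octahydroazulene-1,7-diol | CC=1[C@H](O)C[C@H]2[C@H](CC[C@]2(C)O)C(C)(C)C=1 | intermediate
15 | ethyl 2-[(1S,3aS,5R,8aS)-1-hydroxy-1,4,4,6-tetramethyl-1,2,3,3a,4,5,8,8a-octahydroazulen-5-yl]acetate | CC1=CC[C@H]2[C@H](CC[C@]2(C)O)C(C)(C)[C@@H]1CC(=O)OCC | intermediate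
16 | 2-[(1S,3aS,5R,8aS)-1-hydroxy-1,4,4,6-tetramethyl-1,2,3,3a,4,5,8,8a-octahydroazulen-5-yl]acetic acid | CC1=CC[C@H]2[C@H](CC[C@]2(C)O)C(C)(C)[C@@H]1CC(=O)O | intermediate
17 | 2-methylcyclopentane-1,3-dione | CC1C(=O)CCC1=O | starting material
18 | tert-butyl acrylate | C=CC(=O)OC(C)(C)C | starting material
19 | tert-butyl 3-(1-methyl-2,5-dioxocyclopentyl)propanoate | CC1(CCC(=O)OC(C)(C)C)C(=O)CCC1=O | intermediate
20 | 1-benzyl 8-tert-butyl 5-methyl-4-oxooctanedioate (racemic) | CC(CCC(=O)OC(C)(C)C)C(=O)CCC(=O)OCc1ccccc1 | intermediate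
21 | 8-(benzyloxy)-4-methyl-5,8-dioxooctanoic acid (racemic) | CC(CCC(=O)O)C(=O)CCC(=O)OCc1ccccc1 | intermediate
22 | benzyl 3-(5-methyl-2-oxo-3,4-dihydro-2H-pyran-6-yl)propanoate | CC1=C(CCC(=O)OCc2ccccc2)OC(=O)CC1 | intermediate
23 | 3-(5-methyl-2-oxo-3,4-dihydro-2H-pyran-6-yl)propanoic acid | CC1=C(CCC(=O)O)OC(=O)CC1 | intermediate
24 | 3-(5-methyl-2-oxo-3,4-dihydro-2H-pyran-6-yl)propanoyl chloride | CC1=C(CCC(=O)Cl)OC(=O)CC1 | intermediate
25 | 6-(4-diazo-3-oxobutyl)-5-methyl-3,4-dihydro-2H-pyran-2-one | CC1=C(CCC(=O)C=[N+]=[N-])OC(=O)CC1 | intermediate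
26 | 6-methyl-2-oxatricyclo[4.4.0.0(1,7)]decane-3,8-dione, the enantiomer carrying the future (4aS) carbon (cyclopropane cis-fused to both rings) | C[C@@]12CCC(=O)O[C@@]13CCC(=O)[C@@H]23 | intermediate
27 | (4aS,8aS)-4a-methyl-6-[(triethylsilyl)oxy]-3,4,4a,7,8,8a-hexahydro-2H-chromen-2-one (trans-fused) | CC[Si](CC)(CC)OC1=C[C@]2(C)CCC(=O)O[C@H]2CC1 | intermediate
28 | (4aS,8aS)-5-[(dimethylamino)methyl]-4a-methyloctahydro-2H-chromene-2,6-dione (C5 epimers) | CN(C)CC1[C@]2(C)CCC(=O)O[C@H]2CCC1=O | intermediate
29 | trimethylammonium iodide (methiodide) of 28 | C[N+](C)(C)CC1[C@]2(C)CCC(=O)O[C@H]2CCC1=O.[I-] | intermediate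
30 | (4aS,8aS)-4a-methyl-5-methylideneoctahydro-2H-chromene-2,6-dione | C=C1[C@]2(C)CCC(=O)O[C@H]2CCC1=O | intermediate
31 | 1,3-dioxoisoindolin-2-yl 2-[(1S,3aS,5R,8aS)-1-hydroxy-1,4,4,6-tetramethyl-1,2,3,3a,4,5,8,8a-octahydroazulen-5-yl]acetate | CC1=CC[C@H]2[C@H](CC[C@]2(C)O)C(C)(C)[C@@H]1CC(=O)ON1C(=O)c2ccccc2C1=O | intermediate
32 | (4aS,5R,8aS)-epimer of 33 (axial side chain) | CC1=CC[C@H]2[C@H](CC[C@]2(C)O)C(C)(C)[C@@H]1CC[C@@H]1[C@]2(C)CCC(=O)O[C@H]2CCC1=O | intermediate
33 | (4aS,5S,8aS)-5-{2-[(1S,3aS,5R,8aS)-1-hydroxy-1,4,4,6-tetramethyl-1,2,3,3a,4,5,8,8a-octahydroazulen-5-yl]ethyl}-4a-methyloctahydro-2H-chromene-2,6-dione | CC1=CC[C@H]2[C@H](CC[C@]2(C)O)C(C)(C)[C@@H]1CC[C@H]1[C@]2(C)CCC(=O)O[C@H]2CCC1=O | intermediate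
34 | (4aS,5S,6R,8aS)-6-hydroxy-5-{2-[(1S,3aS,5R,8aS)-1-hydroxy-1,4,4,6-tetramethyl-1,2,3,3a,4,5,8,8a-octahydroazulen-5-yl]ethyl}-4a,6-dimethyloctahydro-2H-chromen-2-one | CC1=CC[C@H]2[C@H](CC[C@]2(C)O)C(C)(C)[C@@H]1CC[C@H]1[C@]2(C)CCC(=O)O[C@H]2CC[C@@]1(C)O | intermediate
35 | CNP0167351.1, (2S,4aS,5S,6R,8aS)-5-{2-[(1S,3aS,5R,8aS)-1-hydroxy-1,4,4,6-tetramethyl-1,2,3,3a,4,5,8,8a-octahydroazulen-5-yl]ethyl}-4a,6-dimethyloctahydro-2H-chromene-2,6-diol | CC1=CC[C@H]2[C@H](CC[C@]2(C)O)C(C)(C)[C@@H]1CC[C@H]1[C@]2(C)CC[C@@H](O)O[C@H]2CC[C@@]1(C)O | target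

**Step count and risks**

Total step count: 20. Longest linear sequence: 13 steps (steps 1–10, then 18–20); the second branch has 10 (steps 11–17, then 18–20).

Steps most likely to fail:

Step 16. The copper catalyst may discriminate poorly between the two faces of the hindered, acyloxy-deactivated tetrasubstituted double bond, or the carbenoid may decay before it reaches it. The fallback gives up asymmetric induction and uses stepwise, established reaction types. It sets out from 25: Rh2(OAc)4 (1 mol%) in CH2Cl2 at 40 °C should give the racemic cyclopropane-fused keto lactone F1, which is isolated. Separate treatment with Et3SiOTf and Et3SiH (Lewis-acid opening of the oxycyclopropyl ketone, silane reduction of the oxocarbenium ion) should give 27 together with its mirror image, the (4aR,8aR)-silyl enol ether F2. Preparative chromatography on a chiral stationary phase separates the two, and the route is rejoined at 27.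

Step 7. The ketyl oxygen may not hold the anti orientation during ring closure (poor facial selectivity at the carbinol carbon), and the product enone may be reduced further by SmI2. The fallback sets the C1 configuration by epoxidation and hydride opening instead. It sets out from 12: the cyclisation is run as before, and the C1-epimeric hydroxy enone F3 is separated from 13. Syn-dehydration of F3 with methyl N-(triethylammoniosulfonyl)carbamate (Burgess reagent) should give the endocyclic alkene F4, in which the ring-fusion hydrogen is anti to the leaving group and is not lost. Epoxidation with m-chloroperbenzoic acid (the enone is inert) should occur on the convex face and give the epoxy enone F5. LiAlH4 then opens the epoxide at the secondary carbon and reduces the enone carbonyl from the convex face, and the route is rejoined at 14.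

Step 18. Radical capture may be slow enough for the homoallylic primary radical to close onto the ring double bond and rearrange, and the α-methylene ketone 30 may dimerise. The fallback is a polar union that sets out from 15 and 27. Reduction of 15 with i-Bu2AlH (−78 °C) should give the aldehyde F6. A Mukaiyama aldol reaction of 27 with F6 (BF3·OEt2, CH2Cl2, −78 °C) should give the β-hydroxy ketone F7 at the regiodefined C5. Dehydration (MsCl, Et3N, then DBU) gives the exocyclic enone F8. Conjugate reduction with [(Ph3P)CuH]6 and DBU equilibration of C5 rejoin the route at 33.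

Further compounds
F1 | step 16 | racemic 6-methyl-2-oxatricyclo[4.4.0.0(1,7)]decane-3,8-dione | CC12CCC(=O)OC13CCC(=O)C23
F2 | step 16 | (4aR,8aR)-4a-methyl-6-[(triethylsilyl)oxy]-3,4,4a,7,8,8a-hexahydro-2H-chromen-2-one | CC[Si](CC)(CC)OC1=C[C@@]2(C)CCC(=O)O[C@@H]2CC1
F3 | step 7 | (1R,3aS,8aS)-1-hydroxy-1,4,4,6-tetramethyl-2,3,3a,4,8,8a-hexahydroazulen-7(1H)-one | CC=1C(=O)C[C@H]2[C@H](CC[C@@]2(C)O)C(C)(C)C=1
F4 | step 7 | (3aS,8aS)-1,4,4,6-tetramethyl-3a,4,8,8a-tetrahydroazulen-7(3H)-one | CC=1C(=O)C[C@H]2[C@H](CC=C2C)C(C)(C)C=1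
F5 | step 7 | 1,2-epoxide of F4 with oxygen on the face of the ring-fusion hydrogens | CC=1C(=O)C[C@H]2[C@H](C[C@@H]3O[C@]23C)C(C)(C)C=1
F6 | step 18 | 2-[(1S,3aS,5R,8aS)-1-hydroxy-1,4,4,6-tetramethyl-1,2,3,3a,4,5,8,8a-octahydroazulen-5-yl]acetaldehyde | CC1=CC[C@H]2[C@H](CC[C@]2(C)O)C(C)(C)[C@@H]1CC=O
F7 | step 18 | (4aS,8aS)-5-{1-hydroxy-2-[(1S,3aS,5R,8aS)-1-hydroxy-1,4,4,6-tetramethyl-1,2,3,3a,4,5,8,8a-octahydroazulen-5-yl]ethyl}-4a-methyloctahydro-2H-chromene-2,6-dione (epimers at the two new centres) | CC1=CC[C@H]2[C@H](CC[C@]2(C)O)C(C)(C)[C@@H]1CC(O)C1[C@]2(C)CCC(=O)O[C@H]2CCC1=O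
F8 | step 18 | (4aS,8aS)-5-{2-[(1S,3aS,5R,8aS)-1-hydroxy-1,4,4,6-tetramethyl-1,2,3,3a,4,5,8,8a-octahydroazulen-5-yl]ethylidene}-4a-methyloctahydro-2H-chromene-2,6-dione (E/Z) | CC1=CC[C@H]2[C@H](CC[C@]2(C)O)C(C)(C)[C@@H]1CC=C1[C@]2(C)CCC(=O)O[C@H]2CCC1=O
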